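**Retrosynthetic overview**

1. The route rests on the two sp3 C3 carbons of the dihydrofuran rings fused to ring A (the central benzene): each is bonded to a 3,5-dioxygenated benzene ring (the pendant ring and ring B) through the ring carbon meta to both oxygens, trans to the C2 4-hydroxyphenyl group, a bond that only an aryl–metal coupling can make.
2. Target ⇒ octabenzyl ether (hydrogenolysis) ⇒ open carbinol: the seven-membered ring is closed last, by Friedel–Crafts attack of ring B on a 2,4-bis(benzyloxy)benzylic cation grown from the two-carbon side chain of ring A.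
3. Both C3–aryl bonds ⇒ a bis(N-acyloxyphthalimide) plus two equivalents of [3,5-bis(benzyloxy)phenyl]zinc chloride, joined in one nickel-catalysed, two-directional, stereoconvergent decarboxylative coupling.
4. Both dihydrofuran rings and the C2 configuration ⇒ enantioselective double rhodium-carbenoid C–H insertion of a ring A bis(aryldiazoacetate) into its two 4-(benzyloxy)benzyl ethers; ring A comes from methyl 3,5-dihydroxyphenylacetate.
5. Ring order: ring A (bought) → the two dihydrofuran rings (step 7) → the seven-membered ring with ring B (step 15).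

Key step: step 11

Assumption: Rh2(S-PTTL)4 (dirhodium tetrakis[N-phthaloyl-(S)-tert-leucinate]) is taken to give the 2R,6R series in step 7; should the sense prove opposite, Rh2(R-PTTL)4 is used with no other change.

Remark on protecting groups: all eight phenols are carried as benzyl ethers, because hydrogenolysis is expected to spare 2,3-diaryl-dihydrobenzofurans where Lewis-acid dealkylation would open them. The side-chain oxygen is carried as a pivalate so that its neighbouring C–H bonds do not compete in the carbenoid step.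

Remark on locants: the tricyclic core is numbered as benzo[1,2-b:5,4-b']difuran; C2/C6 carry the 4-oxygenated phenyl groups, C3/C5 the carboxyl or resorcinol-type aryl groups, C4 the side chain.

Remark on stoichiometry: steps 1, 9 and 11 are twofold reactions that consume two equivalents of a numbered partner; the second equivalent is entered under "Reagents that add atoms".

**Route**

Step 1
Reactants: 1 methyl 2-(3,5-dihydroxyphenyl)acetate; 2 4-(benzyloxy)benzyl chloride (2.2 equiv)
Product: 3 methyl 2-{3,5-bis[(4-(benzyloxy)benzyl)oxy]phenyl}acetate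
Conditions: 2 (2.2 equiv), K2CO3 (3 equiv), KI (cat.), DMF, 60 °C
Reagents that add atoms: 4-(benzyloxy)benzyl chloride (second equivalent of 2), ClCc1ccc(OCc2ccccc2)cc1
Why: Twofold Williamson ether synthesis: each of the two phenoxides is alkylated by one equivalent of the activated benzylic chloride, while the methyl ester and its benzylic CH2 are untouched by carbonate.

Step 2
Reactants: 3 the bis(ether) methyl ester
Product: 4 2-{3,5-bis[(4-(benzyloxy)benzyl)oxy]phenyl}ethanol
Conditions: LiAlH4, THF, 0 °C; aqueous work-up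
Reagents that add atoms: none
Why: Hydride reduction of the ester to the primary alcohol; aryl benzyl ethers are inert to LiAlH4.

Step 3
Reactants: 4 the primary alcohol
Product: 5 2-{3,5-bis[(4-(benzyloxy)benzyl)oxy]phenyl}ethyl pivalate
Conditions: pivaloyl chloride, pyridine, DMAP (cat.), CH2Cl2, 0 °C → rt
Reagents that add atoms: pivaloyl chloride, CC(C)(C)C(Cl)=O
Why: Acylation of the primary alcohol; the acyloxy group deactivates the neighbouring C–H bonds towards the rhodium carbenoid of step 7, and the hindered ester should survive steps 4 to 11.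

Step 4
Reactants: 5 the pivalate
Product: 6 2-{3,5-bis[(4-(benzyloxy)benzyl)oxy]-2,6-dibromophenyl}ethyl pivalate
Conditions: NBS (2.05 equiv), MeCN, 0 °C → rt, dark
Reagents that add atoms: N-bromosuccinimide, O=C1CCC(=O)N1Br
Why: Twofold electrophilic aromatic bromination: ring A, a 1,3-dialkoxy-5-alkylbenzene, is far more electron-rich than the other four rings and reacts at the two positions para to an ether oxygen, which flank the side chain, the position between the two bulky ethers being the slowest.

Step 5
Reactants: 6 the dibromide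
Product: 7 dimethyl 2,2'-{4,6-bis[(4-(benzyloxy)benzyl)oxy]-2-[2-(pivaloyloxy)ethyl]-1,3-phenylene}diacetate
Conditions: BrZnCH2CO2Me (4 equiv, preformed THF solution), Pd2(dba)3 (5 mol%), XPhos (20 mol%), THF, 65 °C
Reagents that add atoms: (2-methoxy-2-oxoethyl)zinc bromide, COC(=O)C[Zn]Br
Why: Twofold palladium-catalysed Negishi coupling of the Reformatsky reagent (α-arylation of a zinc ester enolate), in which the bulky biarylphosphine allows oxidative addition to the doubly ortho-substituted bromides; pivalate and benzyl ethers do not react with the zinc enolate.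

Step 6
Reactants: 7 the bis(arylacetate)
Product: 8 dimethyl 2,2'-{4,6-bis[(4-(benzyloxy)benzyl)oxy]-2-[2-(pivaloyloxy)ethyl]-1,3-phenylene}bis(2-diazoacetate)
Conditions: 4-acetamidobenzenesulfonyl azide (3 equiv), DBU (4 equiv), MeCN, 0 °C → rt
Reagents that add atoms: 4-acetamidobenzenesulfonyl azide, CC(=O)Nc1ccc(cc1)S(=O)(=O)N=[N+]=[N-]
Why: Regitz diazo transfer to the two arylacetate CH2 groups, the only carbon acids present that the amidine base deprotonates (the pivalate has no α-hydrogen).

Step 7
Reactants: 8 the bis(aryldiazoacetate)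
Product: 9 dimethyl (2R,3S,5S,6R)-2,6-bis[4-(benzyloxy)phenyl]-4-[2-(pivaloyloxy)ethyl]-2,3,5,6-tetrahydrobenzo[1,2-b:5,4-b']difuran-3,5-dicarboxylate (cis in both rings)
Conditions: Rh2(S-PTTL)4 (4 mol%), toluene, −60 → −30 °C
Reagents that add atoms: none
Why: Intramolecular 1,5 C–H insertion of each rhodium aryl(ester)carbenoid into the adjacent ArCH2–O group, the established enantioselective entry to cis-2-aryl-2,3-dihydrobenzofuran-3-carboxylates, closes both dihydrofuran rings; the chiral carboxylate ligands fix C2 and C6 as R, any meso isomer from a mismatched second insertion is removed by chromatography so that the twofold-symmetric product is enriched further, and the side-chain C–H bonds next to the pivalate oxygen are deactivated towards the carbenoid.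

Step 8
Reactants: 9 the cis,cis dimethyl ester
Product: 10 (2R,3S,5S,6R)-2,6-bis[4-(benzyloxy)phenyl]-4-[2-(pivaloyloxy)ethyl]-2,3,5,6-tetrahydrobenzo[1,2-b:5,4-b']difuran-3,5-dicarboxylic acid
Conditions: Me3SnOH (10 equiv), 1,2-dichloroethane, 80 °C; then 0.5 M HCl wash
Reagents that add atoms: trimethyltin hydroxide, C[Sn](C)(C)O
Why: Tin hydroxide ester hydrolysis cleaves the methyl esters under neutral conditions and should leave the hindered pivalate, the benzyl ethers and the C2/C6 centres untouched; the C3/C5 configuration of the acid need not be controlled because it is erased in step 11.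

Step 9
Reactants: 10 the diacid; 11 N-hydroxyphthalimide (2.2 equiv)
Product: 12 bis(1,3-dioxoisoindolin-2-yl) (2R,3S,5S,6R)-2,6-bis[4-(benzyloxy)phenyl]-4-[2-(pivaloyloxy)ethyl]-2,3,5,6-tetrahydrobenzo[1,2-b:5,4-b']difuran-3,5-dicarboxylate
Conditions: 11 (2.2 equiv), N,N'-diisopropylcarbodiimide (2.4 equiv), DMAP (cat.), CH2Cl2, rt
Reagents that add atoms: N-hydroxyphthalimide (second equivalent of 11), O=C1c2ccccc2C(=O)N1O
Why: Twofold carbodiimide esterification, one equivalent of N-hydroxyphthalimide per carboxyl group, turns both acids into redox-active esters; the pivalate is untouched and any C3 epimerisation is without consequence.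

Step 10
Reactants: 13 1-bromo-3,5-bis(benzyloxy)benzene
Product: 15 [3,5-bis(benzyloxy)phenyl]zinc chloride, via arylmagnesium bromide 14 (not isolated)
Conditions: Mg turnings, LiCl, THF, 25 °C; then ZnCl2 (1.0 equiv, THF), 0 → 25 °C; used as solution
Reagents that add atoms: zinc chloride, Cl[Zn]Cl
Why: Magnesium insertion into the aryl bromide gives the Grignard reagent, which transmetalates to zinc; the arylzinc chloride is mild enough to spare the esters of 12.

Step 11
Reactants: 12 the bis(N-acyloxyphthalimide); 15 [3,5-bis(benzyloxy)phenyl]zinc chloride (6 equiv)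
Product: 16 2-{(2R,3R,5R,6R)-2,6-bis[4-(benzyloxy)phenyl]-3,5-bis[3,5-bis(benzyloxy)phenyl]-2,3,5,6-tetrahydrobenzo[1,2-b:5,4-b']difuran-4-yl}ethyl pivalate
Conditions: 15 (6 equiv), NiCl2(dme) (40 mol%), 4,4'-di-tert-butyl-2,2'-bipyridine (80 mol%), THF/DMF 3:2, 25 °C; then 1 M HCl
Reagents that add atoms: [3,5-bis(benzyloxy)phenyl]zinc chloride (second equivalent of 15), Cl[Zn]c1cc(OCc2ccccc2)cc(OCc2ccccc2)c1
Why: Low-valent nickel bearing the bipyridine transfers one electron to each N-acyloxyphthalimide, which loses phthalimide anion and CO2 to leave a planar benzylic C3 radical; this is captured by the arylnickel species formed by transmetalation from 15, and reductive elimination from trivalent nickel forms the C3–aryl bond, the closest known reaction type being the decarboxylative Negishi-type arylation of redox-active esters of secondary acids. No ring is closed. Each new stereocentre (C3 and C5) is set when the metal engages the radical on the face opposite the adjacent 4-(benzyloxy)phenyl group at C2 or C6, so the cis configuration of the acid is erased and both centres should emerge trans (3R,5R). The step needs trans delivery and must outrun β-hydride elimination to the benzofuran and opening of the radical by loss of the ring oxygen; the first is secured by the C2 aryl group, the second is countered by excess arylzinc and a high nickel loading, and the third is disfavoured because the C2–O bond lies near the nodal plane of the benzylic radical. The precursor has a twofold axis through ring A, so the two couplings, each consuming one equivalent of 15, are equivalent and either new aryl ring can later become ring B.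

Step 12
Reactants: 16 the diaryl pivalate
Product: 17 2-{(2R,3R,5R,6R)-2,6-bis[4-(benzyloxy)phenyl]-3,5-bis[3,5-bis(benzyloxy)phenyl]-2,3,5,6-tetrahydrobenzo[1,2-b:5,4-b']difuran-4-yl}ethanol
Conditions: iBu2AlH (4 equiv), CH2Cl2, −78 → 0 °C; aqueous work-up
Reagents that add atoms: none
Why: Reductive cleavage of the pivalate by the aluminium hydride frees the primary alcohol; no other reducible group is present.

Step 13
Reactants: 17 the primary alcohol
Product: 18 2-{(2R,3R,5R,6R)-2,6-bis[4-(benzyloxy)phenyl]-3,5-bis[3,5-bis(benzyloxy)phenyl]-2,3,5,6-tetrahydrobenzo[1,2-b:5,4-b']difuran-4-yl}acetaldehyde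
Conditions: Dess–Martin periodinane (1.5 equiv), CH2Cl2, 0 °C → rt
Reagents that add atoms: none
Why: Dess–Martin oxidation gives the arylacetaldehyde under near-neutral conditions without over-oxidation.

Step 14
Reactants: 18 the aldehyde; 19 1-bromo-2,4-bis(benzyloxy)benzene
Product: 21 1-[2,4-bis(benzyloxy)phenyl]-2-{(2R,3R,5R,6R)-2,6-bis[4-(benzyloxy)phenyl]-3,5-bis[3,5-bis(benzyloxy)phenyl]-2,3,5,6-tetrahydrobenzo[1,2-b:5,4-b']difuran-4-yl}ethanol as both carbinol epimers, via arylmagnesium bromide 20 (not isolated)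
Conditions: 19, Mg turnings, THF, 40 °C; then 18, LaCl3·2LiCl (30 mol%), THF, −78 → 0 °C; then aq. NH4Cl
Reagents that add atoms: none
Why: Grignard addition to the aldehyde, with the lanthanum salt to favour addition over enolisation of the arylacetaldehyde; the new carbinol centre is formed as both epimers, which is immaterial because it is ionised in step 15.

Step 15
Reactants: 21 the diaryl carbinol
Product: 22 octa-O-benzyl ether of the target (seven-membered ring closed; diarylmethine carbon R)
Conditions: TsOH·H2O (20 mol%), CH2Cl2, 0 °C → rt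
Reagents that add atoms: none
Why: Acid ionises the doubly oxygen-stabilised benzylic alcohol and the cation is trapped by the ortho carbon (para to one benzyloxy group) of an adjacent 3,5-bis(benzyloxy)phenyl ring in an intramolecular Friedel–Crafts alkylation that closes the seven-membered ring, the two candidate rings being equivalent by the twofold axis; the new diarylmethine centre should be set R because the 2,4-bis(benzyloxy)phenyl group takes the pseudo-axial site, on the face of the C–H bond at the neighbouring furan C3, and so avoids allylic 1,3-strain with the adjacent benzyloxy group of ring B.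

Step 16
Reactants: 22 the octabenzyl ether
Product: 23 CNP0154047.1
Conditions: H2 (1 atm), Pd/C (10 wt%), THF/MeOH 1:1, rt, degassed solvents
Reagents that add atoms: none
Why: Catalytic hydrogenolysis cleaves the eight aryl benzyl ethers, which react much faster than the cyclic benzylic C2–O bonds of the dihydrofurans; no stereocentre is touched.

**Compound list**

1 | methyl 2-(3,5-dihydroxyphenyl)acetate | COC(=O)Cc1cc(O)cc(O)c1 | starting material
2 | 4-(benzyloxy)benzyl chloride | ClCc1ccc(OCc2ccccc2)cc1 | starting material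
3 | methyl 2-{3,5-bis[(4-(benzyloxy)benzyl)oxy]phenyl}acetate | COC(=O)Cc1cc(OCc2ccc(OCc3ccccc3)cc2)cc(OCc2ccc(OCc3ccccc3)cc2)c1 | intermediate
4 | 2-{3,5-bis[(4-(benzyloxy)benzyl)oxy]phenyl}ethanol | OCCc1cc(OCc2ccc(OCc3ccccc3)cc2)cc(OCc2ccc(OCc3ccccc3)cc2)c1 | intermediate
5 | 2-{3,5-bis[(4-(benzyloxy)benzyl)oxy]phenyl}ethyl pivalate | CC(C)(C)C(=O)OCCc1cc(OCc2ccc(OCc3ccccc3)cc2)cc(OCc2ccc(OCc3ccccc3)cc2)c1 | intermediate
6 | 2-{3,5-bis[(4-(benzyloxy)benzyl)oxy]-2,6-dibromophenyl}ethyl pivalate | CC(C)(C)C(=O)OCCc1c(Br)c(OCc2ccc(OCc3ccccc3)cc2)cc(OCc2ccc(OCc3ccccc3)cc2)c1Br | intermediate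
7 | dimethyl 2,2'-{4,6-bis[(4-(benzyloxy)benzyl)oxy]-2-[2-(pivaloyloxy)ethyl]-1,3-phenylene}diacetate | CC(C)(C)C(=O)OCCc1c(CC(=O)OC)c(OCc2ccc(OCc3ccccc3)cc2)cc(OCc2ccc(OCc3ccccc3)cc2)c1CC(=O)OC | intermediate
8 | dimethyl 2,2'-{4,6-bis[(4-(benzyloxy)benzyl)oxy]-2-[2-(pivaloyloxy)ethyl]-1,3-phenylene}bis(2-diazoacetate) | CC(C)(C)C(=O)OCCc1c(C(=[N+]=[N-])C(=O)OC)c(OCc2ccc(OCc3ccccc3)cc2)cc(OCc2ccc(OCc3ccccc3)cc2)c1C(=[N+]=[N-])C(=O)OC | intermediate
9 | dimethyl (2R,3S,5S,6R)-2,6-bis[4-(benzyloxy)phenyl]-4-[2-(pivaloyloxy)ethyl]-2,3,5,6-tetrahydrobenzo[1,2-b:5,4-b']difuran-3,5-dicarboxylate (cis in both rings) | c1ccccc1COc1ccc([C@@H]2Oc3cc4c(c(CCOC(=O)C(C)(C)C)c3[C@@H]2C(=O)OC)[C@H](C(=O)OC)[C@H](c2ccc(OCc5ccccc5)cc2)O4)cc1 | intermediate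
10 | (2R,3S,5S,6R)-2,6-bis[4-(benzyloxy)phenyl]-4-[2-(pivaloyloxy)ethyl]-2,3,5,6-tetrahydrobenzo[1,2-b:5,4-b']difuran-3,5-dicarboxylic acid | c1ccccc1COc1ccc([C@@H]2Oc3cc4c(c(CCOC(=O)C(C)(C)C)c3[C@@H]2C(=O)O)[C@H](C(=O)O)[C@H](c2ccc(OCc5ccccc5)cc2)O4)cc1 | intermediate
11 | N-hydroxyphthalimide | O=C1c2ccccc2C(=O)N1O | starting material
12 | bis(1,3-dioxoisoindolin-2-yl) (2R,3S,5S,6R)-2,6-bis[4-(benzyloxy)phenyl]-4-[2-(pivaloyloxy)ethyl]-2,3,5,6-tetrahydrobenzo[1,2-b:5,4-b']difuran-3,5-dicarboxylate | c1ccccc1COc1ccc([C@@H]2Oc3cc4c(c(CCOC(=O)C(C)(C)C)c3[C@@H]2C(=O)ON2C(=O)c5ccccc5C2=O)[C@H](C(=O)ON2C(=O)c5ccccc5C2=O)[C@H](c2ccc(OCc5ccccc5)cc2)O4)cc1 | intermediate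
13 | 1-bromo-3,5-bis(benzyloxy)benzene | Brc1cc(OCc2ccccc2)cc(OCc2ccccc2)c1 | starting material
14 | [3,5-bis(benzyloxy)phenyl]magnesium bromide | Br[Mg]c1cc(OCc2ccccc2)cc(OCc2ccccc2)c1 | intermediate
15 | [3,5-bis(benzyloxy)phenyl]zinc chloride | Cl[Zn]c1cc(OCc2ccccc2)cc(OCc2ccccc2)c1 | intermediate
16 | 2-{(2R,3R,5R,6R)-2,6-bis[4-(benzyloxy)phenyl]-3,5-bis[3,5-bis(benzyloxy)phenyl]-2,3,5,6-tetrahydrobenzo[1,2-b:5,4-b']difuran-4-yl}ethyl pivalate (trans in both rings) | c1ccccc1COc1ccc([C@@H]2Oc3cc4c(c(CCOC(=O)C(C)(C)C)c3[C@H]2c2cc(OCc5ccccc5)cc(OCc5ccccc5)c2)[C@@H](c2cc(OCc5ccccc5)cc(OCc5ccccc5)c2)[C@H](c2ccc(OCc5ccccc5)cc2)O4)cc1 | intermediate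
17 | 2-{(2R,3R,5R,6R)-2,6-bis[4-(benzyloxy)phenyl]-3,5-bis[3,5-bis(benzyloxy)phenyl]-2,3,5,6-tetrahydrobenzo[1,2-b:5,4-b']difuran-4-yl}ethanol | c1ccccc1COc1ccc([C@@H]2Oc3cc4c(c(CCO)c3[C@H]2c2cc(OCc5ccccc5)cc(OCc5ccccc5)c2)[C@@H](c2cc(OCc5ccccc5)cc(OCc5ccccc5)c2)[C@H](c2ccc(OCc5ccccc5)cc2)O4)cc1 | intermediate
18 | 2-{(2R,3R,5R,6R)-2,6-bis[4-(benzyloxy)phenyl]-3,5-bis[3,5-bis(benzyloxy)phenyl]-2,3,5,6-tetrahydrobenzo[1,2-b:5,4-b']difuran-4-yl}acetaldehyde | c1ccccc1COc1ccc([C@@H]2Oc3cc4c(c(CC=O)c3[C@H]2c2cc(OCc5ccccc5)cc(OCc5ccccc5)c2)[C@@H](c2cc(OCc5ccccc5)cc(OCc5ccccc5)c2)[C@H](c2ccc(OCc5ccccc5)cc2)O4)cc1 | intermediate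
19 | 1-bromo-2,4-bis(benzyloxy)benzene | Brc1ccc(OCc2ccccc2)cc1OCc1ccccc1 | starting material
20 | [2,4-bis(benzyloxy)phenyl]magnesium bromide | Br[Mg]c1ccc(OCc2ccccc2)cc1OCc1ccccc1 | intermediate
21 | 1-[2,4-bis(benzyloxy)phenyl]-2-{(2R,3R,5R,6R)-2,6-bis[4-(benzyloxy)phenyl]-3,5-bis[3,5-bis(benzyloxy)phenyl]-2,3,5,6-tetrahydrobenzo[1,2-b:5,4-b']difuran-4-yl}ethanol (both carbinol epimers) | c1ccccc1COc1ccc([C@@H]2Oc3cc4c(c(CC(O)c5ccc(OCc6ccccc6)cc5OCc5ccccc5)c3[C@H]2c2cc(OCc5ccccc5)cc(OCc5ccccc5)c2)[C@@H](c2cc(OCc5ccccc5)cc(OCc5ccccc5)c2)[C@H](c2ccc(OCc5ccccc5)cc2)O4)cc1 | intermediate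
22 | octa-O-benzyl ether of the target (all eight phenols benzylated; outer dihydrofuran 2R,3R; inner dihydrofuran 2R,3R; diarylmethine carbon of the seven-membered ring R) | c1ccccc1COc1ccc([C@@H]2Oc3cc4c5c(c3[C@H]2c2cc(OCc6ccccc6)cc(OCc6ccccc6)c2)C[C@H](c2ccc(OCc6ccccc6)cc2OCc2ccccc2)c2c(OCc6ccccc6)cc(OCc6ccccc6)cc2[C@H]5[C@H](c2ccc(OCc6ccccc6)cc2)O4)cc1 | intermediate
23 | CNP0154047.1 (octaphenol; outer dihydrofuran 2R,3R with pendant 3,5-dihydroxyphenyl; inner dihydrofuran 2R,3R fused through ring B to the seven-membered ring; diarylmethine carbon R bearing 2,4-dihydroxyphenyl) | Oc1ccc([C@@H]2Oc3cc4c5c(c3[C@H]2c2cc(O)cc(O)c2)C[C@H](c2ccc(O)cc2O)c2c(O)cc(O)cc2[C@H]5[C@H](c2ccc(O)cc2)O4)cc1 | target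

**Step count and risks**

Total step count: 16. Longest linear sequence: 15 steps (steps 1–9 and 11–16; step 10 is the side branch to the arylzinc reagent).

Steps most likely to fail:

Step 11. The two benzylic C3 radicals, each flanked by the side chain on ring A, may be lost to β-hydride elimination (aromatisation to the benzofuran), to reduction or to dimerisation before nickel captures them, or the second coupling may stall. Fallback: set out from diacid 10 and couple it directly with two equivalents of aryl bromide 13 by metallaphotoredox decarboxylative arylation (Ir[dF(CF3)ppy]2(dtbbpy)PF6, NiCl2(dme), 4,4'-di-tert-butyl-2,2'-bipyridine, Cs2CO3, DMF, blue light). Here the carboxylate is oxidised by the excited photocatalyst and the same C3 radical is intercepted by an arylnickel bromide formed by oxidative addition of 13, so neither activated ester nor organozinc is needed. The route is rejoined at 16; this fallback makes no new compound (F0).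

Step 7. Enantiocontrol and the cis, twofold-symmetric outcome may erode for a carbenoid flanked by two ortho substituents, and carbenoid dimerisation may compete. Fallback: set out from 8 and decompose it with achiral Rh2(OAc)4 in CH2Cl2 to the stereo-random cis,cis diester F1 (racemic twofold-symmetric form plus meso form). The meso form is removed on silica and the twofold-symmetric racemate is separated by preparative chromatography on a chiral stationary phase; the 2R,6R enantiomer is 9, where the route is rejoined. Stereocontrol then rests on separation instead of on the catalyst.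

Step 15. Ionisation may stop at the stilbene, the acid may also ionise the C2–O bonds of the dihydrofurans (loss of trans integrity), or the cation may be attacked on the wrong face. Fallback: set out from aldehyde 18 and close the seven-membered ring first, by Lewis-acid-induced intramolecular Friedel–Crafts hydroxyalkylation of ring B (BF3·OEt2, CH2Cl2, −78 °C), to the cyclic benzylic alcohol F2. This is then ionised with catalytic Sc(OTf)3 in the presence of commercial 1,3-bis(benzyloxy)benzene, which attacks the ring-B-stabilised cyclic cation through its C4 from the axial direction. The route is rejoined at 22.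

Further compounds
F0 | step 11 | none | none
F1 | step 7 | dimethyl 2,6-bis[4-(benzyloxy)phenyl]-4-[2-(pivaloyloxy)ethyl]-2,3,5,6-tetrahydrobenzo[1,2-b:5,4-b']difuran-3,5-dicarboxylate, cis in both rings, mixture of racemic twofold-symmetric and meso forms | c1ccccc1COc1ccc(C2Oc3cc4c(c(CCOC(=O)C(C)(C)C)c3C2C(=O)OC)C(C(=O)OC)C(c2ccc(OCc5ccccc5)cc2)O4)cc1
F2 | step 15 | cyclic benzylic alcohol: the octabenzyl-protected seven-membered-ring compound lacking the 2,4-bis(benzyloxy)phenyl group and bearing OH on the ring carbon next to ring B (carbinol configuration undefined) | c1ccccc1COc1ccc([C@@H]2Oc3cc4c5c(c3[C@H]2c2cc(OCc6ccccc6)cc(OCc6ccccc6)c2)CC(O)c2c(OCc6ccccc6)cc(OCc6ccccc6)cc2[C@H]5[C@H](c2ccc(OCc6ccccc6)cc2)O4)cc1
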